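Cuts: (a) the bond from the lactone α-carbon to its benzylic CH2 (lactone enolate + benzylic bromide); (b) C3–C3a of the dihydrobenzofuran; (c) the C2–aryl bond of the flavanone that cut (b) uncovers; (d) in the lactone half, the CH–CH2C(=O) bond.
Enabling feature: ring O1–C2–C3–C3a–C7a together with the exocyclic CH2OH carbon on C3 holds the six ring atoms of a chroman-4-one. With C3a bonded to that exocyclic carbon instead of to C3, the carbon is the C4 carbonyl of a 6-bromo-8-methoxyflavanone, so an oxidative 1,2-shift of this aryl carbon from C4 to C3 rebuilds the target ring.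
Forward, arm 1: ring A is bought, the pyranone is closed on it (chromone), ring B is added at C2, the pyranone is contracted to the dihydrofuran, and C5–Br becomes C5–CH2Br.
Forward, arm 2: the butyrolactone is closed separately from dihydroferulic acid, the two halves are joined last, and one fluoride step frees all three hydroxyl groups.
Stereochemistry: C2 comes from ligand-controlled conjugate arylation, C3 from C2 through the stereospecific shift, lactone C4 from an Evans auxiliary, and lactone C3 from C4 by anti alkylation.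

Key step: step 6

Abbreviations: TBS = tert-butyldimethylsilyl, Piv = pivaloyl, t-BuPyOX = 4-tert-butyl-2-(pyridin-2-yl)-4,5-dihydrooxazole.
Assumption: the chromone is taken to bind to the cationic palladium–PyOX complex as carbocyclic enones do, for which the (S)-ligand gives the (R)-β-aryl ketone. On that model the (R)-ligand gives the (S)-flavanone, and the equally available antipode would be used if the sense proved opposite.

Step 1
Reactants: 1 2'-hydroxy-3'-methoxyacetophenone
Product: 2 1-(5-bromo-2-hydroxy-3-methoxyphenyl)ethan-1-one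
Conditions: NBS (1.05 equiv), MeCN, 0 °C to rt
Reagents that add atoms: N-bromosuccinimide, O=C1CCC(=O)N1Br
Why: Electrophilic aromatic bromination: the phenol directs to C5', its only open ortho/para position and one that is also meta to the acetyl group, and NBS in MeCN should leave the methyl ketone untouched.

Step 2
Reactants: 2 1-(5-bromo-2-hydroxy-3-methoxyphenyl)ethan-1-one; 3 N,N-dimethylformamide dimethyl acetal
Product: 5 6-bromo-8-methoxy-4H-chromen-4-one, via enaminone 4 (not isolated)
Conditions: 3 (2 equiv), toluene, 100 °C; evaporate; conc. aq. HCl, CH2Cl2, 40 °C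
Reagents that add atoms: none
Why: Enaminone route to chromones: the acetal condenses with the acidic methyl ketone to 4, and acid then lets the phenol oxygen add to the β-carbon (6-endo-trig addition–elimination) with loss of dimethylamine to close the pyranone.

Step 3
Reactants: 6 2-methoxy-4-(4,4,5,5-tetramethyl-1,3,2-dioxaborolan-2-yl)phenol
Product: 7 2-methoxy-4-(4,4,5,5-tetramethyl-1,3,2-dioxaborolan-2-yl)phenyl pivalate
Conditions: PivCl (1.2 equiv), Et3N (1.5 equiv), DMAP (5 mol %), CH2Cl2, 0 °C to rt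
Reagents that add atoms: pivaloyl chloride, CC(C)(C)C(=O)Cl
Why: O-acylation of a phenol, which the pinacol boronate tolerates; the pivalate is chosen because it lowers the electron density of ring B for step 6, resists acid and is removed without an extra step in step 7.

Step 4
Reactants: 7 2-methoxy-4-(4,4,5,5-tetramethyl-1,3,2-dioxaborolan-2-yl)phenyl pivalate
Product: 8 [3-methoxy-4-(pivaloyloxy)phenyl]boronic acid
Conditions: NaIO4 (3 equiv), NH4OAc (3 equiv), acetone–H2O (1:1), rt
Reagents that add atoms: water, O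
Why: Periodate glycol cleavage: NaIO4 destroys the pinacol released in the hydrolysis equilibrium and so drives the boronate to the free boronic acid under near-neutral conditions that spare the aryl ester.

Step 5
Reactants: 5 6-bromo-8-methoxy-4H-chromen-4-one; 8 [3-methoxy-4-(pivaloyloxy)phenyl]boronic acid
Product: 9 (S)-6-bromo-8-methoxy-2-[3-methoxy-4-(pivaloyloxy)phenyl]chroman-4-one
Conditions: Pd(OCOCF3)2 (5 mol %), (R)-t-BuPyOX (6 mol %), NH4PF6 (30 mol %), H2O (5 equiv), ClCH2CH2Cl, 60 °C, under air
Reagents that add atoms: none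
Why: Enantioselective conjugate addition of an arylboronic acid to a chromone under cationic divalent palladium: transmetalation, face-selective carbopalladation of C2=C3 inside the pyridine–oxazoline pocket and protonolysis of the palladium enolate set C2 as S, and since no zerovalent palladium takes part the C6–Br bond should survive.

Step 6
Reactants: 9 (S)-6-bromo-8-methoxy-2-[3-methoxy-4-(pivaloyloxy)phenyl]chroman-4-one
Product: 12 methyl (2S,3S)-5-bromo-7-methoxy-2-[3-methoxy-4-(pivaloyloxy)phenyl]-2,3-dihydrobenzofuran-3-carboxylate (2,3-trans), via 4-methoxy-2H-chromene enol ether 10 (not isolated), via trans-3-iodanyl dimethyl ketal 11 (not isolated)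
Conditions: PhI(OAc)2 (1.2 equiv), conc. H2SO4 (0.5 equiv), HC(OMe)3 (solvent), rt; then aq. NaHCO3
Reagents that add atoms: trimethyl orthoformate, COC(OC)OC; water, O
Why: Acid and orthoformate convert the ketone of 9 into its dimethyl ketal and then into enol ether 10, whose C3 attacks trivalent iodine on the face away from the equatorial 2-aryl group while methanol returns to C4, giving the trans iodane 11. In the diequatorial conformer of 11 the C3–I bond lies antiperiplanar to the ring bond C4–C4a, so the fused aryl carbon C4a, pushed by the two ketal oxygens and stabilised by the ortho ring oxygen O1, bridges to C3 (3-exo-tet attack, phenonium ion), iodobenzene leaves, C4–C4a breaks, and the dimethoxycarbenium ion now outside the ring is hydrolysed to the methyl ester on work-up. This is the known oxidative 1,2-aryl shift of flavanones with PhI(OAc)2 or Tl(NO3)3 in trimethyl orthoformate, the cyclic counterpart of the aryl ketone to arylacetate rearrangement. The dihydrofuran ring (O1, C2, C3, C3a, C7a) therefore arises by contraction of the six-membered pyranone and not by an end-to-end cyclisation. The new centre C3 is set by inversion at the carbon that carried iodine, which places the ester trans to the 2-aryl group and gives (2S,3S), also the thermodynamic arrangement at this epimerisable position, while none of the bonds at C2 is broken. The step needs the C4a shift to beat migration of the 2-aryl group (isoflavone), loss of H-2 (flavone) and ionisation of C2–O1: the pivalate makes ring B a poor migrating group and a poor cation stabiliser, and the equatorial 2-aryl group is gauche, not anti, to the C3–I bond.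

Step 7
Reactants: 12 methyl (2S,3S)-5-bromo-7-methoxy-2-[3-methoxy-4-(pivaloyloxy)phenyl]-2,3-dihydrobenzofuran-3-carboxylate
Product: 13 4-[(2S,3R)-5-bromo-3-(hydroxymethyl)-7-methoxy-2,3-dihydrobenzofuran-2-yl]-2-methoxyphenol
Conditions: LiAlH4 (3 equiv), THF, 0 °C; then EtOAc, aq. potassium sodium tartrate
Reagents that add atoms: none
Why: Ester reduction with LiAlH4: hydride addition at 0 °C is faster than enolisation at C3, takes the methyl ester to the primary alcohol (C3 becomes R by priority change only) and cleaves the aryl pivalate in the same flask, while the aryl bromide is inert at this temperature.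

Step 8
Reactants: 13 4-[(2S,3R)-5-bromo-3-(hydroxymethyl)-7-methoxy-2,3-dihydrobenzofuran-2-yl]-2-methoxyphenol
Product: 14 (2S,3R)-5-bromo-3-(TBSO-methyl)-2-(4-TBSO-3-methoxyphenyl)-7-methoxy-2,3-dihydrobenzofuran
Conditions: TBSCl (2.5 equiv), imidazole (5 equiv), DMF, rt
Reagents that add atoms: tert-butyldimethylsilyl chloride, CC(C)(C)[Si](C)(C)Cl
Why: Silyl ether formation on both hydroxyl groups gives base-stable protection that lasts through lithiation and enolate chemistry and is removed in a single fluoride step.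

Step 9
Reactants: 14 (2S,3R)-5-bromo-3-(TBSO-methyl)-2-(4-TBSO-3-methoxyphenyl)-7-methoxy-2,3-dihydrobenzofuran
Product: 17 [(2S,3R)-3-(TBSO-methyl)-2-(4-TBSO-3-methoxyphenyl)-7-methoxy-2,3-dihydrobenzofuran-5-yl]methanol, via aryllithium 15 (not isolated), via aldehyde 16 (not isolated)
Conditions: n-BuLi (1.1 equiv), THF, −78 °C; DMF (3 equiv), −78 to 0 °C; then MeOH, NaBH4, 0 °C
Reagents that add atoms: N,N-dimethylformamide, CN(C)C=O
Why: Bromine–lithium exchange, formylation with DMF and borohydride reduction in one flask: exchange at −78 °C is far faster than any deprotonation, and the silyl and methyl ethers are inert to all three reagents.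

Step 10
Reactants: 17 [(2S,3R)-3-(TBSO-methyl)-2-(4-TBSO-3-methoxyphenyl)-7-methoxy-2,3-dihydrobenzofuran-5-yl]methanol
Product: 18 (2S,3R)-5-(bromomethyl)-3-(TBSO-methyl)-2-(4-TBSO-3-methoxyphenyl)-7-methoxy-2,3-dihydrobenzofuran
Conditions: CBr4 (1.3 equiv), PPh3 (1.3 equiv), CH2Cl2, 0 °C; short silica plug, used at once
Reagents that add atoms: carbon tetrabromide, BrC(Br)(Br)Br
Why: Appel reaction: the benzylic alcohol is converted into the bromide through its alkoxyphosphonium salt under neutral conditions that the silyl ethers tolerate, and the bromide, activated by the para ring oxygen O1, is not stored.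

Step 11
Reactants: 19 3-(4-hydroxy-3-methoxyphenyl)propanoic acid (dihydroferulic acid)
Product: 21 3-(4-TBSO-3-methoxyphenyl)propanoic acid, via silyl ester 20 (not isolated)
Conditions: TBSCl (2.3 equiv), imidazole (5 equiv), DMF, rt; then THF–H2O–AcOH, rt
Reagents that add atoms: tert-butyldimethylsilyl chloride, CC(C)(C)[Si](C)(C)Cl
Why: Silylation of phenol and acid followed by selective hydrolysis of the far more labile silyl ester is the standard way to a phenol-protected acid.

Step 12
Reactants: 21 3-(4-TBSO-3-methoxyphenyl)propanoic acid; 22 (S)-4-benzyloxazolidin-2-one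
Product: 24 (S)-4-benzyl-3-[3-(4-TBSO-3-methoxyphenyl)propanoyl]oxazolidin-2-one, via mixed pivalic anhydride 23 (not isolated)
Conditions: PivCl (1.1 equiv), Et3N (2.5 equiv), THF, −20 °C; then LiCl (1.1 equiv), 22, −20 °C to rt
Reagents that add atoms: none
Why: N-Acylation of the Evans auxiliary through a mixed anhydride, in which the hindered pivaloyl carbonyl directs attack to the wanted acyl group.

Step 13
Reactants: 24 (S)-4-benzyl-3-[3-(4-TBSO-3-methoxyphenyl)propanoyl]oxazolidin-2-one; 25 tert-butyl bromoacetate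
Product: 27 tert-butyl (R)-4-[(S)-4-benzyl-2-oxooxazolidin-3-yl]-3-(4-TBSO-3-methoxybenzyl)-4-oxobutanoate, via sodium Z-enolate 26 (not isolated)
Conditions: NaN(SiMe3)2 (1.1 equiv), THF, −78 °C; 25 (2 equiv), −78 to −40 °C
Reagents that add atoms: none
Why: Evans asymmetric alkylation: the chelated Z-enolate 26 is shielded on one face by the 4-benzyl group, so the bromoacetate enters from the other face and sets the future lactone C4 as R.

Step 14
Reactants: 27 tert-butyl (R)-4-[(S)-4-benzyl-2-oxooxazolidin-3-yl]-3-(4-TBSO-3-methoxybenzyl)-4-oxobutanoate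
Product: 29 (R)-4-(4-TBSO-3-methoxybenzyl)dihydrofuran-2(3H)-one, via hydroxy ester 28 (not isolated)
Conditions: LiBH4 (2 equiv), THF, 0 °C to rt; aqueous work-up; then CF3CO2H–CH2Cl2 (1:4), rt
Reagents that add atoms: none
Why: Reductive removal of the auxiliary with LiBH4, to which the hindered tert-butyl ester is inert, and acid-induced lactonisation (5-exo-trig acyl substitution) of 28, which is not purified because it begins to lactonise by itself; the stereocentre is not touched and the aryl silyl ether withstands CF3CO2H.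

Step 15
Reactants: 29 (R)-4-(4-TBSO-3-methoxybenzyl)dihydrofuran-2(3H)-one; 18 (2S,3R)-5-(bromomethyl)-3-(TBSO-methyl)-2-(4-TBSO-3-methoxyphenyl)-7-methoxy-2,3-dihydrobenzofuran
Product: 31 tris-TBS ether of isolappaol A: (3R,4R)-4-(4-TBSO-3-methoxybenzyl)-3-{[(2S,3R)-3-(TBSO-methyl)-2-(4-TBSO-3-methoxyphenyl)-7-methoxy-2,3-dihydrobenzofuran-5-yl]methyl}dihydrofuran-2(3H)-one, via lithium enolate 30 (not isolated)
Conditions: LiN(SiMe3)2 (1.1 equiv), THF, −78 °C; 18 (0.9 equiv), DMPU, −78 to −30 °C
Reagents that add atoms: none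
Why: Diastereoselective enolate alkylation of a β-substituted γ-butyrolactone, the standard entry to trans-dibenzylbutyrolactone lignans: the β-benzyl group blocks one face of 30, the bromide enters anti and sets lactone C3 as R (trans, also the thermodynamic arrangement), and material derived from any minor enantiomer of 18 becomes a diastereomer that can be removed here.

Step 16
Reactants: 31 tris-TBS ether of isolappaol A
Product: 32 isolappaol A
Conditions: Bu4NF (4 equiv), AcOH (4 equiv), THF, 0 °C to rt
Reagents that add atoms: none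
Why: Fluoride-induced desilylation of all three silyl ethers; the AcOH buffer keeps phenoxide basicity low, so neither the lactone α-centre nor the C2–O1 bond para to the freed phenol (quinone methide opening) is put at risk.

Compound list
1 | 2'-hydroxy-3'-methoxyacetophenone | CC(=O)c1cccc(OC)c1O | starting material
2 | 1-(5-bromo-2-hydroxy-3-methoxyphenyl)ethan-1-one | CC(=O)c1cc(Br)cc(OC)c1O | intermediate
3 | N,N-dimethylformamide dimethyl acetal | COC(OC)N(C)C | starting material
4 | (E)-1-(5-bromo-2-hydroxy-3-methoxyphenyl)-3-(dimethylamino)prop-2-en-1-one | CN(C)/C=C/C(=O)c1cc(Br)cc(OC)c1O | intermediate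
5 | 6-bromo-8-methoxy-4H-chromen-4-one | O=c1ccoc2c(OC)cc(Br)cc12 | intermediate
6 | 2-methoxy-4-(4,4,5,5-tetramethyl-1,3,2-dioxaborolan-2-yl)phenol | COc1cc(B2OC(C)(C)C(C)(C)O2)ccc1O | starting material
7 | 2-methoxy-4-(4,4,5,5-tetramethyl-1,3,2-dioxaborolan-2-yl)phenyl pivalate | COc1cc(B2OC(C)(C)C(C)(C)O2)ccc1OC(=O)C(C)(C)C | intermediate
8 | [3-methoxy-4-(pivaloyloxy)phenyl]boronic acid | COc1cc(B(O)O)ccc1OC(=O)C(C)(C)C | intermediate
9 | (S)-6-bromo-8-methoxy-2-[3-methoxy-4-(pivaloyloxy)phenyl]chroman-4-one | O=C1C[C@@H](c2ccc(OC(=O)C(C)(C)C)c(OC)c2)Oc2c(OC)cc(Br)cc21 | intermediate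
10 | (S)-6-bromo-4,8-dimethoxy-2-[3-methoxy-4-(pivaloyloxy)phenyl]-2H-chromene | COC1=C[C@@H](c2ccc(OC(=O)C(C)(C)C)c(OC)c2)Oc2c(OC)cc(Br)cc21 | intermediate
11 | 2,3-trans-3-[acetoxy(phenyl)-λ3-iodanyl]-6-bromo-4,4,8-trimethoxy-2-[3-methoxy-4-(pivaloyloxy)phenyl]chromane (C2 arranged as in 9) | COC1(OC)[C@H](I(OC(C)=O)c2ccccc2)[C@@H](c2ccc(OC(=O)C(C)(C)C)c(OC)c2)Oc2c(OC)cc(Br)cc21 | intermediate
12 | methyl (2S,3S)-5-bromo-7-methoxy-2-[3-methoxy-4-(pivaloyloxy)phenyl]-2,3-dihydrobenzofuran-3-carboxylate (trans) | COC(=O)[C@H]1c2cc(Br)cc(OC)c2O[C@@H]1c1ccc(OC(=O)C(C)(C)C)c(OC)c1 | intermediate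
13 | 4-[(2S,3R)-5-bromo-3-(hydroxymethyl)-7-methoxy-2,3-dihydrobenzofuran-2-yl]-2-methoxyphenol | OC[C@H]1c2cc(Br)cc(OC)c2O[C@@H]1c1ccc(O)c(OC)c1 | intermediate
14 | (2S,3R)-5-bromo-3-(TBSO-methyl)-2-(4-TBSO-3-methoxyphenyl)-7-methoxy-2,3-dihydrobenzofuran | CC(C)(C)[Si](C)(C)OC[C@H]1c2cc(Br)cc(OC)c2O[C@@H]1c1ccc(O[Si](C)(C)C(C)(C)C)c(OC)c1 | intermediate
15 | 5-lithio analogue of 14 | CC(C)(C)[Si](C)(C)OC[C@H]1c2cc([Li])cc(OC)c2O[C@@H]1c1ccc(O[Si](C)(C)C(C)(C)C)c(OC)c1 | intermediate
16 | (2S,3R)-3-(TBSO-methyl)-2-(4-TBSO-3-methoxyphenyl)-7-methoxy-2,3-dihydrobenzofuran-5-carbaldehyde | CC(C)(C)[Si](C)(C)OC[C@H]1c2cc(C=O)cc(OC)c2O[C@@H]1c1ccc(O[Si](C)(C)C(C)(C)C)c(OC)c1 | intermediate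
17 | [(2S,3R)-3-(TBSO-methyl)-2-(4-TBSO-3-methoxyphenyl)-7-methoxy-2,3-dihydrobenzofuran-5-yl]methanol | CC(C)(C)[Si](C)(C)OC[C@H]1c2cc(CO)cc(OC)c2O[C@@H]1c1ccc(O[Si](C)(C)C(C)(C)C)c(OC)c1 | intermediate
18 | (2S,3R)-5-(bromomethyl)-3-(TBSO-methyl)-2-(4-TBSO-3-methoxyphenyl)-7-methoxy-2,3-dihydrobenzofuran | CC(C)(C)[Si](C)(C)OC[C@H]1c2cc(CBr)cc(OC)c2O[C@@H]1c1ccc(O[Si](C)(C)C(C)(C)C)c(OC)c1 | intermediate
19 | 3-(4-hydroxy-3-methoxyphenyl)propanoic acid | COc1cc(CCC(=O)O)ccc1O | starting material
20 | TBS 3-(4-TBSO-3-methoxyphenyl)propanoate | COc1cc(CCC(=O)O[Si](C)(C)C(C)(C)C)ccc1O[Si](C)(C)C(C)(C)C | intermediate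
21 | 3-(4-TBSO-3-methoxyphenyl)propanoic acid | COc1cc(CCC(=O)O)ccc1O[Si](C)(C)C(C)(C)C | intermediate
22 | (S)-4-benzyloxazolidin-2-one | O=C1N[C@@H](Cc2ccccc2)CO1 | starting material
23 | 3-(4-TBSO-3-methoxyphenyl)propanoic pivalic anhydride | COc1cc(CCC(=O)OC(=O)C(C)(C)C)ccc1O[Si](C)(C)C(C)(C)C | intermediate
24 | (S)-4-benzyl-3-[3-(4-TBSO-3-methoxyphenyl)propanoyl]oxazolidin-2-one | COc1cc(CCC(=O)N2[C@@H](Cc3ccccc3)COC2=O)ccc1O[Si](C)(C)C(C)(C)C | intermediate
25 | tert-butyl bromoacetate | CC(C)(C)OC(=O)CBr | starting material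
26 | sodium Z-enolate of 24 | [Na+].[O-]/C(=C\Cc1ccc(O[Si](C)(C)C(C)(C)C)c(OC)c1)N1[C@@H](Cc2ccccc2)COC1=O | intermediate
27 | tert-butyl (R)-4-[(S)-4-benzyl-2-oxooxazolidin-3-yl]-3-(4-TBSO-3-methoxybenzyl)-4-oxobutanoate | COc1cc(C[C@H](CC(=O)OC(C)(C)C)C(=O)N2[C@@H](Cc3ccccc3)COC2=O)ccc1O[Si](C)(C)C(C)(C)C | intermediate
28 | tert-butyl (R)-3-(hydroxymethyl)-4-(4-TBSO-3-methoxyphenyl)butanoate | COc1cc(C[C@H](CC(=O)OC(C)(C)C)CO)ccc1O[Si](C)(C)C(C)(C)C | intermediate
29 | (R)-4-(4-TBSO-3-methoxybenzyl)dihydrofuran-2(3H)-one | COc1cc(C[C@H]2COC(=O)C2)ccc1O[Si](C)(C)C(C)(C)C | intermediate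
30 | lithium enolate of 29 | COc1cc(C[C@H]2COC([O-])=C2)ccc1O[Si](C)(C)C(C)(C)C.[Li+] | intermediate
31 | tris-TBS ether of isolappaol A, (3R,4R) in the lactone and (2S,3R) in the dihydrobenzofuran | COc1cc(C[C@H]2COC(=O)[C@@H]2Cc2cc(OC)c3c(c2)[C@H](CO[Si](C)(C)C(C)(C)C)[C@@H](c2ccc(O[Si](C)(C)C(C)(C)C)c(OC)c2)O3)ccc1O[Si](C)(C)C(C)(C)C | intermediate
32 | isolappaol A | COc1cc(C[C@H]2COC(=O)[C@@H]2Cc2cc(OC)c3c(c2)[C@H](CO)[C@@H](c2ccc(O)c(OC)c2)O3)ccc1O | target

Total step count: 16.
Longest linear sequence: 10 steps (1, 2, 5, 6, 7, 8, 9, 10, 15, 16). The arm from 6 is equally long and the lactone arm takes 6 steps to the target.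

Steps most likely to fail

Step 6. The 2-aryl group or H-2 may move from C2 faster than C4a shifts, methanol may displace the iodane at C3, and the strong acid may open the C2–O1 bond and erode the configuration. The fallback sets out from 9 and comes back at 12. It runs the same C4-to-C3 shift of C4a through a carbene/ketene manifold, free of acid and oxidant. Compound 9 is deprotonated with LiN(SiMe3)2 at −78 °C and acylated with CF3CO2CH2CF3 to the 3-trifluoroacetylflavanone F1. MsN3, Et3N and H2O in MeCN (detrifluoroacetylative diazo transfer) then give the 3-diazoflavanone F2. Irradiation in MeOH starts the Wolff rearrangement, in which the s-Z-locked diazoketone loses N2 as C4a moves to C3, and the ring-contracted ketene F3 adds methanol. Protonation on the face away from the 2-aryl group may give the cis ester F4 beside 12, and a catalytic amount of DBU in toluene should equilibrate it to the trans ester 12.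

Step 5. Carbopalladation may be slow enough for protodeboronation of 8 to take over, facial selectivity may be poor or of the opposite sense, and retro-oxa-Michael opening of the product may erode its enantiopurity. The fallback sets out from 2 and comes back at 9. It replaces asymmetric C–C bond formation by a racemic chalcone route with kinetic resolution. Vanillin is acylated with PivCl to 4-formyl-2-methoxyphenyl pivalate F5. A BF3·OEt2-mediated Claisen–Schmidt condensation with 2, which spares the aryl ester, gives the 2'-hydroxychalcone F6. NaOAc in refluxing EtOH closes F6 by oxa-Michael addition to the racemic flavanone F7. Noyori-type asymmetric transfer hydrogenation with RuCl(p-cymene)[(R,R)-TsDPEN] in HCO2H–Et3N should reduce the matched (R)-enantiomer to the cis-(2R,4R)-flavan-4-ol F8 and leave (S)-flavanone 9, which is separated by chromatography.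

Step 15. The electron-rich benzylic bromide may ionise and self-condense before C-alkylation, and proton transfer between product and enolate may lead to double alkylation or incomplete conversion. The fallback sets out from 14 and 29 and comes back at 31. It avoids the bromide altogether. Step 9 is stopped before the borohydride so that aldehyde 16 is isolated, and enolate 30 adds to it at −78 °C (aldol addition, anti to the β-benzyl group) to give the 3,4-trans aldol adduct F9 as carbinol epimers. PhOC(S)Cl and DMAP convert both epimers into the phenyl thionocarbonate F10. Bu3SnH and AIBN in toluene at 90 °C (Barton–McCombie deoxygenation) remove the oxygen by a radical path, which avoids the benzylic cation that would cyclise onto the neighbouring arene, and deliver 31.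

Further compounds
F1 | step 6 | (2S)-6-bromo-8-methoxy-2-[3-methoxy-4-(pivaloyloxy)phenyl]-3-(trifluoroacetyl)chroman-4-one (C3 enolisable) | O=C1C(C(=O)C(F)(F)F)[C@@H](c2ccc(OC(=O)C(C)(C)C)c(OC)c2)Oc2c(OC)cc(Br)cc21
F2 | step 6 | 6-bromo-3-diazo-8-methoxy-2-[3-methoxy-4-(pivaloyloxy)phenyl]chroman-4-one (C2 arranged as in 9, descriptor R by priority change) | O=C1C(=[N+]=[N-])[C@@H](c2ccc(OC(=O)C(C)(C)C)c(OC)c2)Oc2c(OC)cc(Br)cc21
F3 | step 6 | ketene, 5-bromo-7-methoxy-2-[3-methoxy-4-(pivaloyloxy)phenyl]-3-(oxomethylidene)-2,3-dihydrobenzofuran (C2 arranged as in 9) | O=C=C1c2cc(Br)cc(OC)c2O[C@@H]1c1ccc(OC(=O)C(C)(C)C)c(OC)c1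
F4 | step 6 | methyl (2S,3R)-5-bromo-7-methoxy-2-[3-methoxy-4-(pivaloyloxy)phenyl]-2,3-dihydrobenzofuran-3-carboxylate (cis) | COC(=O)[C@@H]1c2cc(Br)cc(OC)c2O[C@@H]1c1ccc(OC(=O)C(C)(C)C)c(OC)c1
F5 | step 5 | 4-formyl-2-methoxyphenyl pivalate | COc1cc(C=O)ccc1OC(=O)C(C)(C)C
F6 | step 5 | (E)-1-(5-bromo-2-hydroxy-3-methoxyphenyl)-3-[3-methoxy-4-(pivaloyloxy)phenyl]prop-2-en-1-one | O=C(/C=C/c1ccc(OC(=O)C(C)(C)C)c(OC)c1)c1cc(Br)cc(OC)c1O
F7 | step 5 | racemic 6-bromo-8-methoxy-2-[3-methoxy-4-(pivaloyloxy)phenyl]chroman-4-one | O=C1CC(c2ccc(OC(=O)C(C)(C)C)c(OC)c2)Oc2c(OC)cc(Br)cc21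
F8 | step 5 | (2R,4R)-6-bromo-8-methoxy-2-[3-methoxy-4-(pivaloyloxy)phenyl]chroman-4-ol (2,4-cis) | O[C@@H]1C[C@H](c2ccc(OC(=O)C(C)(C)C)c(OC)c2)Oc2c(OC)cc(Br)cc21
F9 | step 15 | aldol adduct of 30 and 16, 3,4-trans in the lactone, carbinol epimers | COc1cc(C[C@H]2COC(=O)[C@@H]2C(O)c2cc(OC)c3c(c2)[C@H](CO[Si](C)(C)C(C)(C)C)[C@@H](c2ccc(O[Si](C)(C)C(C)(C)C)c(OC)c2)O3)ccc1O[Si](C)(C)C(C)(C)C
F10 | step 15 | O-phenyl thionocarbonate of F9 | COc1cc(C[C@H]2COC(=O)[C@@H]2C(OC(=S)Oc4ccccc4)c2cc(OC)c3c(c2)[C@H](CO[Si](C)(C)C(C)(C)C)[C@@H](c2ccc(O[Si](C)(C)C(C)(C)C)c(OC)c2)O3)ccc1O[Si](C)(C)C(C)(C)C
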